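**Retrosynthetic overview**

- Target ⇒ ring B by a biomimetic cation–olefin cyclization (C1–C8 bond) of a dearomatized benzoylphloroglucinol dienone that carries two identical (R)-lavandulyl arms on one carbon. One arm becomes C6–C7–C8; the other stays as the C5 side chain.
- Dienone ⇒ one-pot double C-lavandulylation (alkylative dearomatization) of a 2-O-methyl-3-prenyl benzoylphloroglucinol. The methyl ether is placed on the arene, so the enol ether regiochemistry is fixed before the cyclization.
- Arene ⇒ 2,4,6-trihydroxybenzophenone by C-prenylation and a protect/methylate/deprotect sequence. (S)-Lavandulyl triflate ⇒ Evans deconjugative α-prenylation of an N-senecioyl oxazolidinone.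
- Ring order: ring A (the phloroglucinol ring) comes with the arene and is dearomatized in the alkylation; ring B (C1, C5–C9) is formed last and sets C1 and C5.

Assumption: 2,4,6-trihydroxybenzophenone is taken as a purchased material, and the target is the 2-methoxy enol ether exactly as drawn (PPAP numbering: C1 prenyl bridgehead next to C8, C5 lavandulyl bridgehead).

The stereochemistry was checked by hand from the SMILES. The target is (1R,5R,7R) with a (2R) side chain and a 7-exo prenyl group. C7 and the side-chain centre have the same spatial arrangement, so both come from (S)-lavandulol.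

**Route**

Step 1
Reactants: 1 (S)-4-benzyl-1,3-oxazolidin-2-one; 2 3-methylbut-2-enoyl chloride
Product: 3 (4S)-4-benzyl-3-(3-methylbut-2-enoyl)-1,3-oxazolidin-2-one
Conditions: n-BuLi (1.05 equiv), THF, −78 °C; then 2, −78 → 0 °C
Reagents that add atoms: none
Why: Acylation of the N-lithiated oxazolidinone by the acid chloride (Evans imide formation) is fast at −78 °C and creates no stereocentre.

Step 2
Reactants: 3 (4S)-4-benzyl-3-(3-methylbut-2-enoyl)-1,3-oxazolidin-2-one; 4 prenyl bromide (1-bromo-3-methylbut-2-ene)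
Product: 5 (4S)-4-benzyl-3-[(2S)-5-methyl-2-(prop-1-en-2-yl)hex-4-enoyl]-1,3-oxazolidin-2-one
Conditions: NaHMDS (1.1 equiv), THF, −78 °C; then 4 (3 equiv), −78 → −30 °C
Reagents that add atoms: none
Why: NaHMDS removes a γ-proton to give the chelated Z-dienolate, which is alkylated at the α-carbon on the face opposite the benzyl group (Evans deconjugative α-alkylation), setting the (2S) centre that later becomes both C7 and the side-chain centre; the minor diastereomer is removed by chromatography.

Step 3
Reactants: 5 (4S)-4-benzyl-3-[(2S)-5-methyl-2-(prop-1-en-2-yl)hex-4-enoyl]-1,3-oxazolidin-2-one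
Product: 6 (S)-lavandulol, (2S)-5-methyl-2-(prop-1-en-2-yl)hex-4-en-1-ol
Conditions: LiBH4, THF, 0 → 23 °C
Reagents that add atoms: none
Why: Hydride attacks the exocyclic imide carbonyl (reductive removal of the Evans auxiliary) to give the primary alcohol with the α-centre and both alkenes untouched, and the auxiliary is recovered.

Step 4
Reactants: 6 (S)-lavandulol
Product: 7 (S)-lavandulyl triflate, (2S)-5-methyl-2-(prop-1-en-2-yl)hex-4-en-1-yl trifluoromethanesulfonate
Conditions: Tf2O, 2,6-lutidine, CH2Cl2, −78 °C; used at once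
Reagents that add atoms: trifluoromethanesulfonic anhydride (Tf2O), O=S(=O)(OS(=O)(=O)C(F)(F)F)C(F)(F)F
Why: O-Triflation of the primary alcohol at −78 °C with a hindered base leaves the β-stereocentre and the alkenes alone and gives an electrophile reactive enough for C-alkylation of hindered phenoxides.

Step 5
Reactants: 8 2,4,6-trihydroxybenzophenone; 4 prenyl bromide
Product: 9 phenyl[2,4,6-trihydroxy-3-(3-methylbut-2-en-1-yl)phenyl]methanone
Conditions: 10% aq. KOH, 0 °C; 4 (0.9 equiv)
Reagents that add atoms: none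
Why: C-Alkylation of the phloroglucinol phenoxide in water (C-prenylation of an acylphloroglucinol) with the bromide as limiting reagent gives the mono-C-prenyl compound, and because C3 and C5 of 8 are equivalent only one regioisomer can form.

Step 6
Reactants: 9 phenyl[2,4,6-trihydroxy-3-(3-methylbut-2-en-1-yl)phenyl]methanone
Product: 10 [2-hydroxy-4,6-bis(methoxymethoxy)-3-(3-methylbut-2-en-1-yl)phenyl](phenyl)methanone
Conditions: MOMCl (2.1 equiv), iPr2NEt, CH2Cl2, 0 °C
Reagents that add atoms: chloromethyl methyl ether (MOMCl), COCCl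
Why: Williamson-type MOM etherification takes the free 4-OH and the less hindered 6-OH, while the 2-OH, hydrogen-bonded to the carbonyl and flanked by benzoyl and prenyl, is left.

Step 7
Reactants: 10 [2-hydroxy-4,6-bis(methoxymethoxy)-3-(3-methylbut-2-en-1-yl)phenyl](phenyl)methanone
Product: 11 [2-methoxy-4,6-bis(methoxymethoxy)-3-(3-methylbut-2-en-1-yl)phenyl](phenyl)methanone
Conditions: MeI, K2CO3, DMF, 40 °C
Reagents that add atoms: iodomethane (MeI), CI
Why: Williamson methylation of the only remaining phenol puts the methyl group on the oxygen between the benzoyl and prenyl carbons, which is the enol ether oxygen of the target.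

Step 8
Reactants: 11 [2-methoxy-4,6-bis(methoxymethoxy)-3-(3-methylbut-2-en-1-yl)phenyl](phenyl)methanone
Product: 12 [4,6-dihydroxy-2-methoxy-3-(3-methylbut-2-en-1-yl)phenyl](phenyl)methanone
Conditions: HCl (1.5 M), MeOH, 23 °C
Reagents that add atoms: none
Why: Acid-catalysed transacetalization to methanol removes both MOM ethers at room temperature, under which the aryl methyl ether and the prenyl group survive.

Step 9
Reactants: 12 [4,6-dihydroxy-2-methoxy-3-(3-methylbut-2-en-1-yl)phenyl](phenyl)methanone; 7 (S)-lavandulyl triflate (2.4 equiv)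
Product: 14 4-benzoyl-5-hydroxy-3-methoxy-2-(3-methylbut-2-en-1-yl)-6,6-bis[(2R)-5-methyl-2-(prop-1-en-2-yl)hex-4-en-1-yl]cyclohexa-2,4-dien-1-one, via mono-lavandulyl benzophenone 13 (not isolated)
Conditions: LiHMDS (3.3 equiv), toluene/THF 4:1, −78 °C; then 7, −78 → 0 °C; aq. NH4Cl
Reagents that add atoms: none
Why: Alkylative dearomatization by SN2 C-alkylation of the lithium phenoxide: the first triflate reacts at the only free ring carbon (13) and the second at the same carbon, because it alone lies between two lithium oxides while the prenyl carbon is flanked by the OMe group; the quaternary carbon carries two identical arms, so no new stereocentre arises, and the arms keep the lavandulol configuration (R only through a CIP priority change).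

Step 10
Reactants: 14 4-benzoyl-5-hydroxy-3-methoxy-2-(3-methylbut-2-en-1-yl)-6,6-bis[(2R)-5-methyl-2-(prop-1-en-2-yl)hex-4-en-1-yl]cyclohexa-2,4-dien-1-one
Product: 15 (1R,5R,7R)-3-benzoyl-2-methoxy-8,8-dimethyl-1,7-bis(3-methylbut-2-en-1-yl)-5-[(2R)-5-methyl-2-(prop-1-en-2-yl)hex-4-en-1-yl]bicyclo[3.3.1]non-2-ene-4,9-dione
Conditions: HCO2H (98%), 15 → 23 °C, stopped at about 90% conversion
Reagents that add atoms: none
Why: Proposed new method: formic acid protonates an isopropenyl group with π-participation of the prenyl-bearing terminus of the dienol ether, so the arm that can reach a chair transition state with its prenyl group equatorial closes the C1–C8 bond (the arms are diastereotopic and the quaternary carbon is not a stereocentre, so all material can use the matched arm), which sets C1 and C5 as R relative to the pre-set C7 (7-exo), leaves the other arm as the C5 side chain, and gives the 2-methoxy enone directly when the C2 oxocarbenium ion loses the enol proton; closest known reaction type: formic acid-mediated cation–olefin cyclization of dearomatized acylphloroglucinol enol ethers to bicyclo[3.3.1]nonane PPAP cores (Stork–Eschenmoser-type chair cyclization).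

**Compound list**

1 | (S)-4-benzyl-1,3-oxazolidin-2-one | O=C1OC[C@H](Cc2ccccc2)N1 | starting material
2 | 3-methylbut-2-enoyl chloride | CC(C)=CC(=O)Cl | starting material
3 | (4S)-4-benzyl-3-(3-methylbut-2-enoyl)-1,3-oxazolidin-2-one | CC(C)=CC(=O)N1[C@@H](Cc2ccccc2)COC1=O | intermediate
4 | prenyl bromide (1-bromo-3-methylbut-2-ene) | CC(C)=CCBr | starting material
5 | (4S)-4-benzyl-3-[(2S)-5-methyl-2-(prop-1-en-2-yl)hex-4-enoyl]-1,3-oxazolidin-2-one | C=C(C)[C@H](CC=C(C)C)C(=O)N1[C@@H](Cc2ccccc2)COC1=O | intermediate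
6 | (S)-lavandulol, (2S)-5-methyl-2-(prop-1-en-2-yl)hex-4-en-1-ol | C=C(C)[C@H](CC=C(C)C)CO | intermediate
7 | (S)-lavandulyl triflate, (2S)-5-methyl-2-(prop-1-en-2-yl)hex-4-en-1-yl trifluoromethanesulfonate | C=C(C)[C@H](CC=C(C)C)COS(=O)(=O)C(F)(F)F | intermediate
8 | 2,4,6-trihydroxybenzophenone | O=C(c1ccccc1)c1c(O)cc(O)cc1O | starting material
9 | phenyl[2,4,6-trihydroxy-3-(3-methylbut-2-en-1-yl)phenyl]methanone | CC(C)=CCc1c(O)cc(O)c(C(=O)c2ccccc2)c1O | intermediate
10 | [2-hydroxy-4,6-bis(methoxymethoxy)-3-(3-methylbut-2-en-1-yl)phenyl](phenyl)methanone | CC(C)=CCc1c(OCOC)cc(OCOC)c(C(=O)c2ccccc2)c1O | intermediate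
11 | [2-methoxy-4,6-bis(methoxymethoxy)-3-(3-methylbut-2-en-1-yl)phenyl](phenyl)methanone | CC(C)=CCc1c(OCOC)cc(OCOC)c(C(=O)c2ccccc2)c1OC | intermediate
12 | [4,6-dihydroxy-2-methoxy-3-(3-methylbut-2-en-1-yl)phenyl](phenyl)methanone | CC(C)=CCc1c(O)cc(O)c(C(=O)c2ccccc2)c1OC | intermediate
13 | {4,6-dihydroxy-2-methoxy-3-(3-methylbut-2-en-1-yl)-5-[(2R)-5-methyl-2-(prop-1-en-2-yl)hex-4-en-1-yl]phenyl}(phenyl)methanone | C=C(C)[C@H](CC=C(C)C)Cc1c(O)c(CC=C(C)C)c(OC)c(C(=O)c2ccccc2)c1O | intermediate
14 | 4-benzoyl-5-hydroxy-3-methoxy-2-(3-methylbut-2-en-1-yl)-6,6-bis[(2R)-5-methyl-2-(prop-1-en-2-yl)hex-4-en-1-yl]cyclohexa-2,4-dien-1-one (one tautomer drawn) | C=C(C)[C@H](CC=C(C)C)CC1(C[C@@H](CC=C(C)C)C(C)=C)C(=O)C(CC=C(C)C)=C(OC)C(C(=O)c2ccccc2)=C1O | intermediate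
15 | (1R,5R,7R)-3-benzoyl-2-methoxy-8,8-dimethyl-1,7-bis(3-methylbut-2-en-1-yl)-5-[(2R)-5-methyl-2-(prop-1-en-2-yl)hex-4-en-1-yl]bicyclo[3.3.1]non-2-ene-4,9-dione | C=C(C)[C@H](CC=C(C)C)C[C@@]12C[C@@H](CC=C(C)C)C(C)(C)[C@@](CC=C(C)C)(C1=O)C(OC)=C(C(=O)c1ccccc1)C2=O | target

**Step count**

Total steps: 10. Longest linear sequence: 6 steps (8 → 9 → 10 → 11 → 12 → 14 → 15). The side-chain branch 1 → 3 → 5 → 6 → 7 joins at step 9 and is also 6 steps to 15.

**Three steps most likely to fail, with fallbacks**

1. Step 10, the cyclization. Risks: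
- the enol oxygen may trap the cation to give a pyran;
- the second isopropenyl group or a prenyl group may be protonated, leading to alkene isomerization or over-reaction;
- the mismatched arm may close to the 7-endo isomer;
- closure onto the benzoyl-bearing carbon is possible.

The fallback makes only one arm ionizable and sets out from 6 and 13, returning at 15. (S)-Lavandulol 6 is hydromethoxylated at the isopropenyl group only, by hydrogen-atom-transfer Markovnikov hydroalkoxylation (Co(salen), divalent cobalt, N-fluoro-2,4,6-trimethylpyridinium tetrafluoroborate, PhSiH3, MeOH; the 1,1-disubstituted alkene reacts before the trisubstituted one). This gives (2R)-2-(2-methoxypropan-2-yl)-5-methylhex-4-en-1-ol F1. Triflation (Tf2O, 2,6-lutidine, −78 °C) gives the methoxy-arm triflate F2. Compound 13, made and isolated by running step 9 with one equivalent of 7, is alkylated with F2 (LiHMDS) to give the mixed dienone F3 together with its C6 epimer F4. BF3·OEt2 with 2,6-di-tert-butyl-4-methylpyridine in CH2Cl2 at −60 °C ionizes only the tertiary methyl ether, with no Brønsted acid to touch the isopropenyl or prenyl groups. F3 closes through the same chair transition state to 15; F4 gives the 7-endo isomer, which is separated. The cost is that about half of the material is in the unproductive epimer.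

2. Step 9, the double alkylative dearomatization. Risks are O-alkylation, slow SN2 at the β-branched triflate when the quaternary carbon is formed, and alkylation at the prenyl-bearing carbon. The fallback makes the first C–C bond from an aryl–metal, which cannot O-alkylate; it sets out from 11 and returns at 14 through 13. Compound 11 is zincated between its two MOM ethers with TMPZnCl·LiCl (THF, 25–60 °C; directed metalation, the ketone is tolerated) to give the arylzinc chloride F5. (S)-Lavandulyl iodide F6 is made from 6 with I2, PPh3 and imidazole. Negishi coupling of F5 with F6 (Pd2(dba)3, tricyclopentylphosphine, N-methylimidazole, THF/NMP, 80 °C) gives the coupled bis-MOM ether F7. HCl in MeOH, as in step 8, gives 13, and a single LiHMDS alkylation with 7 gives 14.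

3. Step 6, the selective bis-MOM protection. The risk is that the second MOM group goes to the 2-OH instead of the 6-OH, which would end with the methyl ether on the wrong oxygen. The fallback fixes the regiochemistry by symmetry and a para-Claisen rearrangement; it sets out from 8 and returns at 12.
- The free 4-OH of 8 is protected (MOMCl 1.0 equiv, iPr2NEt) to give the mono-MOM ether F8.
- One of the two equivalent chelated phenols is methylated (MeI 1.0 equiv, K2CO3, acetone) to give the methyl ether F9.
- The last phenol is O-prenylated with 4 (K2CO3, DMF) to give the prenyl ether F10.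
- Heating in N,N-diethylaniline at 190 °C brings about the aromatic Claisen–Cope rearrangement, which carries the prenyl group to the ring carbon para to that oxygen, between OMe and OMOM, to give the C-prenyl phenol F11.
- HCl in MeOH then gives 12.

**Further compounds**

F1 | step 10 | (2R)-2-(2-methoxypropan-2-yl)-5-methylhex-4-en-1-ol | COC(C)(C)[C@H](CC=C(C)C)CO
F2 | step 10 | (2R)-2-(2-methoxypropan-2-yl)-5-methylhex-4-en-1-yl trifluoromethanesulfonate | COC(C)(C)[C@H](CC=C(C)C)COS(=O)(=O)C(F)(F)F
F3 | step 10 | (6S)-4-benzoyl-5-hydroxy-3-methoxy-6-[(2R)-2-(2-methoxypropan-2-yl)-5-methylhex-4-en-1-yl]-2-(3-methylbut-2-en-1-yl)-6-[(2R)-5-methyl-2-(prop-1-en-2-yl)hex-4-en-1-yl]cyclohexa-2,4-dien-1-one | C=C(C)[C@H](CC=C(C)C)C[C@@]1(C[C@@H](CC=C(C)C)C(C)(C)OC)C(=O)C(CC=C(C)C)=C(OC)C(C(=O)c2ccccc2)=C1O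
F4 | step 10 | (6R)-4-benzoyl-5-hydroxy-3-methoxy-6-[(2R)-2-(2-methoxypropan-2-yl)-5-methylhex-4-en-1-yl]-2-(3-methylbut-2-en-1-yl)-6-[(2R)-5-methyl-2-(prop-1-en-2-yl)hex-4-en-1-yl]cyclohexa-2,4-dien-1-one | C=C(C)[C@H](CC=C(C)C)C[C@]1(C[C@@H](CC=C(C)C)C(C)(C)OC)C(=O)C(CC=C(C)C)=C(OC)C(C(=O)c2ccccc2)=C1O
F5 | step 9 | [3-benzoyl-4-methoxy-2,6-bis(methoxymethoxy)-5-(3-methylbut-2-en-1-yl)phenyl]zinc chloride | CC(C)=CCc1c(OCOC)c([Zn]Cl)c(OCOC)c(C(=O)c2ccccc2)c1OC
F6 | step 9 | (S)-lavandulyl iodide, (2S)-1-iodo-5-methyl-2-(prop-1-en-2-yl)hex-4-ene | C=C(C)[C@H](CC=C(C)C)CI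
F7 | step 9 | {2-methoxy-4,6-bis(methoxymethoxy)-3-(3-methylbut-2-en-1-yl)-5-[(2R)-5-methyl-2-(prop-1-en-2-yl)hex-4-en-1-yl]phenyl}(phenyl)methanone | C=C(C)[C@H](CC=C(C)C)Cc1c(OCOC)c(CC=C(C)C)c(OC)c(C(=O)c2ccccc2)c1OCOC
F8 | step 6 | [2,6-dihydroxy-4-(methoxymethoxy)phenyl](phenyl)methanone | COCOc1cc(O)c(C(=O)c2ccccc2)c(O)c1
F9 | step 6 | [2-hydroxy-6-methoxy-4-(methoxymethoxy)phenyl](phenyl)methanone | COCOc1cc(O)c(C(=O)c2ccccc2)c(OC)c1
F10 | step 6 | {2-methoxy-4-(methoxymethoxy)-6-[(3-methylbut-2-en-1-yl)oxy]phenyl}(phenyl)methanone | COCOc1cc(OCC=C(C)C)c(C(=O)c2ccccc2)c(OC)c1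
F11 | step 6 | [6-hydroxy-2-methoxy-4-(methoxymethoxy)-3-(3-methylbut-2-en-1-yl)phenyl](phenyl)methanone | COCOc1cc(O)c(C(=O)c2ccccc2)c(OC)c1CC=C(C)C
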